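Everything rests on cutting ring B at B2–B3 and B4–B5, so that it is assembled from a four-carbon cyclobutenone and a two-carbon siloxyalkyne. The step exploits the pattern of ring B: the prenyl carbon B3 lies between the oxygenated carbons B2 and B4, B6 is oxygenated too, and B1 carries the benzylic CH2 to ring A. In one thermal operation the benzannulation should close ring B with prenyl, three oxygens and the diarylmethane link in place, leaving only B5 open for the acetyl group. Its precursor is a racemic 3-ethoxy-4-benzylcyclobutenone that already holds the complete ring A as a bis(methoxymethyl) ether.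

Key step: step 9

Remark: ring B carbons are labelled B1 (CH2), B2 (OH), B3 (prenyl), B4 (OH), B5 (acetyl), B6 (OH). Ring A positions are named by their substituents. Ar stands for 3-acetyl-6-methoxy-2,4-bis(methoxymethoxy)-5-methylphenyl, that is ring A bound through the carbon that carries the CH2 bridge in the target (MOM = methoxymethyl). The target has no stereocentre, so the chiral intermediates (the cyclobutenones and the cyclohexadienone) are taken as racemates.

Step 1
Reactants: 1 2-methylbenzene-1,3,5-triol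
Product: 2 1-(2,4,6-trihydroxy-3-methylphenyl)ethan-1-one
Conditions: Ac2O (1.1 equiv), BF3·OEt2, 25 → 60 °C; then aq. NaOAc
Reagents that add atoms: acetic anhydride, CC(=O)OC(C)=O
Why: Friedel–Crafts C-acylation of the phloroglucinol should stop after one acetyl group, since the two free ring carbons are equivalent and the boron-chelated aryl ketone is deactivated towards a second acylation.

Step 2
Reactants: 2 1-(2,4,6-trihydroxy-3-methylphenyl)ethan-1-one
Product: 3 1-(2,6-dihydroxy-4-methoxy-3-methylphenyl)ethan-1-one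
Conditions: Me2SO4 (1.05 equiv), K2CO3 (1.1 equiv), acetone, 25 °C
Reagents that add atoms: dimethyl sulfate, COS(=O)(=O)OC
Why: Williamson O-methylation under stoichiometric control should take the hydroxyl para to the acetyl group (the future methoxy oxygen of ring A), the most acidic one and the only one that cannot hydrogen-bond to the carbonyl.

Step 3
Reactants: 3 1-(2,6-dihydroxy-4-methoxy-3-methylphenyl)ethan-1-one
Product: 5 3-acetyl-2,4-dihydroxy-6-methoxy-5-methylbenzaldehyde, via iminium chloride 4 (not isolated)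
Conditions: POCl3 (1.2 equiv), DMF, MeCN, 0 → 25 °C; then H2O, 40 °C
Reagents that add atoms: N,N-dimethylformamide, CN(C)C=O; water, O
Why: Vilsmeier–Haack formylation should strike the only free ring carbon, which is activated by three oxygens, at a temperature at which the methyl ketone does not yet react with the chloroiminium salt, and water then hydrolyses the iminium ion.

Step 4
Reactants: 5 3-acetyl-2,4-dihydroxy-6-methoxy-5-methylbenzaldehyde
Product: 6 3-acetyl-6-methoxy-2,4-bis(methoxymethoxy)-5-methylbenzaldehyde (ArCHO)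
Conditions: NaH (2.2 equiv), MOMCl (2.5 equiv), DMF, 0 → 25 °C
Reagents that add atoms: chloromethyl methyl ether, COCCl
Why: Williamson etherification of the bis-phenoxide, formed irreversibly by NaH because both hydroxyls are chelated to carbonyl groups, should cap both ring A phenols as acetals that resist the bases, ketenes and heat ahead.

Step 5
Reactants: 6 ArCHO; 7 2,2-dimethyl-1,3-dioxane-4,6-dione (Meldrum's acid)
Product: 9 5-(ArCH2)-2,2-dimethyl-1,3-dioxane-4,6-dione, via arylidene Meldrum's acid 8 (not isolated)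
Conditions: Hantzsch ester (1.1 equiv), L-proline (20 mol%), EtOH, 25 °C
Reagents that add atoms: none
Why: In this reductive Knoevenagel alkylation the aldehyde condenses with the acidic methylene and the very electrophilic arylidene takes a hydride from the Hantzsch ester, while the hindered aryl ketone stays out.

Step 6
Reactants: 9 5-(ArCH2)-2,2-dimethyl-1,3-dioxane-4,6-dione
Product: 11 3-Ar-propanoic acid, via arylmethylmalonic acid 10 (not isolated)
Conditions: pyridine/H2O (10:1), 100 °C; then cold aq. citric acid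
Reagents that add atoms: water, O
Why: Hydrolysis of the dioxanedione releases acetone and a malonic acid that should decarboxylate at this temperature, and the basic medium leaves the MOM ethers alone.

Step 7
Reactants: 11 3-Ar-propanoic acid; 12 ethoxyacetylene
Product: 15 4-(ArCH2)-3-ethoxycyclobut-2-en-1-one (racemic), via acid chloride 13 (not isolated), via aldoketene 14 (not isolated)
Conditions: Me2C=C(Cl)NMe2 (1.1 equiv), CH2Cl2, 0 → 25 °C; then added slowly to 12 (3 equiv), Et3N (1.5 equiv), CH2Cl2, 25 → 40 °C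
Reagents that add atoms: none
Why: The α-chloroenamine makes the acid chloride without HCl (safe for the MOM ethers), Et3N eliminates HCl to the aldoketene, and a ketene–alkyne [2+2] cycloaddition, in which the nucleophilic terminal carbon of the ynol ether bonds to the ketene carbonyl carbon, should give the 3-ethoxy-4-substituted cyclobutenone with a racemic C4 stereocentre that is erased in step 9.

Step 8
Reactants: 16 ethyl 4-methylpent-3-enoate
Product: 19 triisopropyl[(5-methylhex-4-en-1-yn-1-yl)oxy]silane, via dibromo enolate 17 (not isolated), via lithium ynolate 18 (not isolated)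
Conditions: CH2Br2, LiTMP (lithium 2,2,6,6-tetramethylpiperidide), THF, −78 °C; LiN(SiMe3)2; n-BuLi, −78 → 0 °C; then i-Pr3SiCl, −78 → 25 °C
Reagents that add atoms: dibromomethane, BrCBr; chlorotri(propan-2-yl)silane, CC(C)[Si](Cl)(C(C)C)C(C)C
Why: In this Kowalski ester homologation LiCHBr2 should add to the ester faster than it deprotonates it at −78 °C, the dibromo enolate undergoes bromine–lithium exchange and a 1,2-shift to the ynolate, and the bulky chlorosilane silylates at oxygen.

Step 9
Reactants: 15 4-(ArCH2)-3-ethoxycyclobut-2-en-1-one; 19 triisopropyl[(5-methylhex-4-en-1-yn-1-yl)oxy]silane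
Product: 24 2-(ArCH2)-3-ethoxy-6-(3-methylbut-2-en-1-yl)-5-[(triisopropylsilyl)oxy]phenol, via vinylketene 20 (not isolated), via cyclobutenone adduct 21 (not isolated), via dienylketene 22 (not isolated), via cyclohexadienone 23 (not isolated)
Conditions: 19 (1.5 equiv), toluene (0.5 M), 110 °C, sealed tube
Reagents that add atoms: none
Why: Proposed new method: thermal 4π electrocyclic opening of 15 should give vinylketene 20, whose carbonyl carbon (the future B2) is attacked by the nucleophilic, prenyl-bearing carbon of the siloxyalkyne in a [2+2] cycloaddition that forms B2–B3 and B4–B5, and adduct 21 reopens (4π) to dienylketene 22. Ring B then closes by a thermal disrotatory 6π electrocyclisation that re-forms B1–B2, and tautomerisation of the B1 hydrogen of dienone 23 gives the phenol. The closest known reaction type is the Danheiser benzannulation of 3-alkyl- and 3-arylcyclobutenones with triisopropylsiloxyalkynes to resorcinol monosilyl ethers; the extension is the 3-alkoxy group, which as part of a vinylogous ester should raise the temperature of the first ring opening without changing the polarity of the ketene. No stereocentre remains, because C4 of 15 becomes the aromatic carbon B1. The one selectivity needed is the orientation of the ketene–alkyne addition, which the siloxy oxygen secures by making only the remote alkyne carbon nucleophilic; the masked ring A phenols leave no nucleophile to intercept the ketenes.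

Step 10
Reactants: 24 2-(ArCH2)-3-ethoxy-6-(3-methylbut-2-en-1-yl)-5-[(triisopropylsilyl)oxy]phenol
Product: 25 2-(ArCH2)-3-ethoxy-4-iodo-6-(3-methylbut-2-en-1-yl)-5-[(triisopropylsilyl)oxy]phenol
Conditions: NIS (1.05 equiv), CH2Cl2, −40 °C, dark
Reagents that add atoms: N-iodosuccinimide, O=C1CCC(=O)N1I
Why: Electrophilic aromatic iodination should occur at B5, the only free ring carbon, para to the free phenol and ortho to two ether oxygens, because at low temperature this arene is far more nucleophilic than the trisubstituted alkene of the prenyl group.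

Step 11
Reactants: 25 2-(ArCH2)-3-ethoxy-4-iodo-6-(3-methylbut-2-en-1-yl)-5-[(triisopropylsilyl)oxy]phenol
Product: 27 1-{3-(ArCH2)-2-ethoxy-4-hydroxy-5-(3-methylbut-2-en-1-yl)-6-[(triisopropylsilyl)oxy]phenyl}ethan-1-one, via enol ether 26 (not isolated)
Conditions: CH2=C(OEt)SnBu3 (1.5 equiv), Pd(PPh3)4 (10 mol%), CuI (20 mol%), DMF, 80 °C; then 1 M HCl, THF, 0 → 25 °C, brief
Reagents that add atoms: tributyl(1-ethoxyethenyl)stannane, CCCC[Sn](CCCC)(CCCC)C(=C)OCC; water, O
Why: Stille coupling with the 1-ethoxyvinyl stannane as an acetyl anion equivalent should place the two-carbon unit on B5 under neutral conditions (a Friedel–Crafts acylation would expose the prenyl group and the acetals to strong acid), and brief dilute acid hydrolyses the enol ether to the methyl ketone.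

Step 12
Reactants: 27 1-{3-(ArCH2)-2-ethoxy-4-hydroxy-5-(3-methylbut-2-en-1-yl)-6-[(triisopropylsilyl)oxy]phenyl}ethan-1-one
Product: 28 1-{3-[(3-acetyl-2,4-dihydroxy-6-methoxy-5-methylphenyl)methyl]-2,4-dihydroxy-5-(3-methylbut-2-en-1-yl)-6-[(triisopropylsilyl)oxy]phenyl}ethan-1-one
Conditions: MgI2·OEt2 (8 equiv), toluene/Et2O, 80 °C; then aq. NH4Cl
Reagents that add atoms: none
Why: In this chelation-controlled ether cleavage magnesium bridges the B5 carbonyl and the B6 ether oxygen (the bulky silyl ether at B4 cannot compete for the carbonyl) so that iodide removes the ethyl group by SN2, the two MOM acetals flanking the ring A acetyl group bind magnesium through their own oxygens and the carbonyl and should fall as well, the ring A methyl ether has no ortho carbonyl and stays, and a Lewis acid this mild should spare the prenyl group next to the free phenol.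

Step 13
Reactants: 28 1-{3-[(3-acetyl-2,4-dihydroxy-6-methoxy-5-methylphenyl)methyl]-2,4-dihydroxy-5-(3-methylbut-2-en-1-yl)-6-[(triisopropylsilyl)oxy]phenyl}ethan-1-one
Product: 29 mallotojaponin
Conditions: Bu4NF (1.2 equiv), AcOH (1.5 equiv), THF, 0 °C
Reagents that add atoms: none
Why: Fluoride-induced desilylation of the aryl silyl ether, buffered with acetic acid, should free the B4 phenol without any acid or Lewis acid that could cyclise the prenyl group onto the B2 or B4 oxygen.

Compound list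
1 | 2-methylbenzene-1,3,5-triol | Cc1c(O)cc(O)cc1O | starting material
2 | 1-(2,4,6-trihydroxy-3-methylphenyl)ethan-1-one | CC(=O)c1c(O)cc(O)c(C)c1O | intermediate
3 | 1-(2,6-dihydroxy-4-methoxy-3-methylphenyl)ethan-1-one | COc1cc(O)c(C(C)=O)c(O)c1C | intermediate
4 | N-[(3-acetyl-2,4-dihydroxy-6-methoxy-5-methylphenyl)methylidene]-N-methylmethanaminium chloride (formed in the flask) | C[N+](C)=Cc1c(OC)c(C)c(O)c(C(C)=O)c1O.[Cl-] | intermediate
5 | 3-acetyl-2,4-dihydroxy-6-methoxy-5-methylbenzaldehyde | O=Cc1c(OC)c(C)c(O)c(C(C)=O)c1O | intermediate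
6 | 3-acetyl-6-methoxy-2,4-bis(methoxymethoxy)-5-methylbenzaldehyde | O=Cc1c(OC)c(C)c(OCOC)c(C(C)=O)c1OCOC | intermediate
7 | 2,2-dimethyl-1,3-dioxane-4,6-dione | CC1(C)OC(=O)CC(=O)O1 | starting material
8 | 5-{[3-acetyl-6-methoxy-2,4-bis(methoxymethoxy)-5-methylphenyl]methylidene}-2,2-dimethyl-1,3-dioxane-4,6-dione (formed in the flask) | CC1(C)OC(=O)C(=Cc2c(OC)c(C)c(OCOC)c(C(C)=O)c2OCOC)C(=O)O1 | intermediate
9 | 5-{[3-acetyl-6-methoxy-2,4-bis(methoxymethoxy)-5-methylphenyl]methyl}-2,2-dimethyl-1,3-dioxane-4,6-dione | CC1(C)OC(=O)C(Cc2c(OC)c(C)c(OCOC)c(C(C)=O)c2OCOC)C(=O)O1 | intermediate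
10 | 2-{[3-acetyl-6-methoxy-2,4-bis(methoxymethoxy)-5-methylphenyl]methyl}propanedioic acid (formed in the flask) | OC(=O)C(Cc1c(OC)c(C)c(OCOC)c(C(C)=O)c1OCOC)C(=O)O | intermediate
11 | 3-[3-acetyl-6-methoxy-2,4-bis(methoxymethoxy)-5-methylphenyl]propanoic acid | OC(=O)CCc1c(OC)c(C)c(OCOC)c(C(C)=O)c1OCOC | intermediate
12 | ethoxyethyne (ethoxyacetylene) | C#COCC | starting material
13 | 3-[3-acetyl-6-methoxy-2,4-bis(methoxymethoxy)-5-methylphenyl]propanoyl chloride (formed in the flask) | ClC(=O)CCc1c(OC)c(C)c(OCOC)c(C(C)=O)c1OCOC | intermediate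
14 | 3-[3-acetyl-6-methoxy-2,4-bis(methoxymethoxy)-5-methylphenyl]prop-1-en-1-one (aldoketene, formed in the flask) | O=C=CCc1c(OC)c(C)c(OCOC)c(C(C)=O)c1OCOC | intermediate
15 | 4-{[3-acetyl-6-methoxy-2,4-bis(methoxymethoxy)-5-methylphenyl]methyl}-3-ethoxycyclobut-2-en-1-one (racemic) | CCOC1=CC(=O)C1Cc1c(OC)c(C)c(OCOC)c(C(C)=O)c1OCOC | intermediate
16 | ethyl 4-methylpent-3-enoate | CCOC(=O)CC=C(C)C | starting material
17 | lithium 1,1-dibromo-5-methylhexa-1,4-dien-2-olate (formed in the flask) | [Li]OC(CC=C(C)C)=C(Br)Br | intermediate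
18 | lithium 5-methylhex-4-en-1-yn-1-olate (formed in the flask) | [Li]OC#CCC=C(C)C | intermediate
19 | triisopropyl[(5-methylhex-4-en-1-yn-1-yl)oxy]silane | CC(C)=CCC#CO[Si](C(C)C)(C(C)C)C(C)C | intermediate
20 | (3Z)-5-Ar-3-ethoxypenta-1,3-dien-1-one (vinylketene, formed in the flask) | O=C=C/C(OCC)=C/Cc1c(OC)c(C)c(OCOC)c(C(C)=O)c1OCOC | intermediate
21 | 4-[(1Z)-3-Ar-1-ethoxyprop-1-en-1-yl]-2-(3-methylbut-2-en-1-yl)-3-[(triisopropylsilyl)oxy]cyclobut-2-en-1-one (racemic, formed in the flask) | O=C1C(CC=C(C)C)=C(O[Si](C(C)C)(C(C)C)C(C)C)C1/C(OCC)=C/Cc1c(OC)c(C)c(OCOC)c(C(C)=O)c1OCOC | intermediate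
22 | (3E,5Z)-7-Ar-5-ethoxy-2-(3-methylbut-2-en-1-yl)-3-[(triisopropylsilyl)oxy]hepta-1,3,5-trien-1-one (dienylketene, formed in the flask) | O=C=C(CC=C(C)C)/C(O[Si](C(C)C)(C(C)C)C(C)C)=C\C(OCC)=C\Cc1c(OC)c(C)c(OCOC)c(C(C)=O)c1OCOC | intermediate
23 | 6-(ArCH2)-5-ethoxy-2-(3-methylbut-2-en-1-yl)-3-[(triisopropylsilyl)oxy]cyclohexa-2,4-dien-1-one (racemic, formed in the flask) | O=C1C(CC=C(C)C)=C(O[Si](C(C)C)(C(C)C)C(C)C)C=C(OCC)C1Cc1c(OC)c(C)c(OCOC)c(C(C)=O)c1OCOC | intermediate
24 | 1-{3-[(6-ethoxy-2-hydroxy-3-(3-methylbut-2-en-1-yl)-4-[(triisopropylsilyl)oxy]phenyl)methyl]-4-methoxy-2,6-bis(methoxymethoxy)-5-methylphenyl}ethan-1-one | CCOc1cc(O[Si](C(C)C)(C(C)C)C(C)C)c(CC=C(C)C)c(O)c1Cc1c(OC)c(C)c(OCOC)c(C(C)=O)c1OCOC | intermediate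
25 | 2-(ArCH2)-3-ethoxy-4-iodo-6-(3-methylbut-2-en-1-yl)-5-[(triisopropylsilyl)oxy]phenol | CCOc1c(I)c(O[Si](C(C)C)(C(C)C)C(C)C)c(CC=C(C)C)c(O)c1Cc1c(OC)c(C)c(OCOC)c(C(C)=O)c1OCOC | intermediate
26 | 2-(ArCH2)-3-ethoxy-4-(1-ethoxyethenyl)-6-(3-methylbut-2-en-1-yl)-5-[(triisopropylsilyl)oxy]phenol (formed in the flask) | CCOc1c(C(=C)OCC)c(O[Si](C(C)C)(C(C)C)C(C)C)c(CC=C(C)C)c(O)c1Cc1c(OC)c(C)c(OCOC)c(C(C)=O)c1OCOC | intermediate
27 | 1-{3-(ArCH2)-2-ethoxy-4-hydroxy-5-(3-methylbut-2-en-1-yl)-6-[(triisopropylsilyl)oxy]phenyl}ethan-1-one | CCOc1c(C(C)=O)c(O[Si](C(C)C)(C(C)C)C(C)C)c(CC=C(C)C)c(O)c1Cc1c(OC)c(C)c(OCOC)c(C(C)=O)c1OCOC | intermediate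
28 | 1-{3-[(3-acetyl-2,4-dihydroxy-6-methoxy-5-methylphenyl)methyl]-2,4-dihydroxy-5-(3-methylbut-2-en-1-yl)-6-[(triisopropylsilyl)oxy]phenyl}ethan-1-one | Oc1c(C(C)=O)c(O[Si](C(C)C)(C(C)C)C(C)C)c(CC=C(C)C)c(O)c1Cc1c(OC)c(C)c(O)c(C(C)=O)c1O | intermediate
29 | mallotojaponin, 1-{3-[(3-acetyl-2,4,6-trihydroxy-5-(3-methylbut-2-en-1-yl)phenyl)methyl]-2,6-dihydroxy-4-methoxy-5-methylphenyl}ethan-1-one | COc1c(C)c(O)c(C(C)=O)c(O)c1Cc1c(O)c(CC=C(C)C)c(O)c(C(C)=O)c1O | target

Total step count: 13. Longest linear sequence: 12 steps (steps 1–7 and 9–13); step 8 is a one-step side branch.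

Steps most likely to fail

Step 9 (proposed new method). The vinylogous ester ring of 15 may open too slowly, so that the siloxyalkyne rearranges or the ketenes dimerise or acylate the product phenol before cycloaddition and ring closure. The fallback uses only known chemistry and no pericyclic step. It sets out from ring A monomer 3, which in a Mannich reaction with Me2NH and aqueous CH2O at its one free ring carbon should give 1-{3-[(dimethylamino)methyl]-2,6-dihydroxy-4-methoxy-5-methylphenyl}ethan-1-one F1. In parallel, commercial 2,4,6-trihydroxyacetophenone is C-prenylated (prenyl bromide, aqueous KOH) to 1-[2,4,6-trihydroxy-3-(3-methylbut-2-en-1-yl)phenyl]ethan-1-one F2. Heating F1 with F2 in dioxane at 100 °C should expel dimethylamine to the ortho-quinone methide 2-acetyl-3-hydroxy-5-methoxy-4-methyl-6-methylidenecyclohexa-2,4-dien-1-one F3, which is trapped at the one free ring carbon of F2. The fallback comes back to the route at target 29.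

Step 11. Oxidative addition or transmetalation may stall at the iodide flanked by the silyl ether and the ethoxy group, so that protodeiodination takes over. The fallback sets out from 24 and leaves out step 10. Vilsmeier–Haack formylation at B5 (POCl3, DMF, 0 °C) should lead through the B5 iminium chloride F4 to 2-ethoxy-4-hydroxy-3-(ArCH2)-5-(3-methylbut-2-en-1-yl)-6-[(triisopropylsilyl)oxy]benzaldehyde F5. MeTi(OiPr)3 then adds to the aldehyde only, not to the hindered ring A ketone, to give racemic 2-(ArCH2)-3-ethoxy-4-(1-hydroxyethyl)-6-(3-methylbut-2-en-1-yl)-5-[(triisopropylsilyl)oxy]phenol F6. Oxidation of this benzylic alcohol with MnO2 comes back to the route at ketone 27.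

Step 12. Attack of iodide on the ethyl group is slower than on a methyl group and may not reach completion at a temperature the prenyl group tolerates, or a MOM ether may survive. The fallback sets out from 27. The B2 phenol is capped (TBSOTf, 2,6-lutidine, CH2Cl2, −78 °C) to 1-{3-(ArCH2)-4-[(tert-butyldimethylsilyl)oxy]-2-ethoxy-5-(3-methylbut-2-en-1-yl)-6-[(triisopropylsilyl)oxy]phenyl}ethan-1-one F7, so that neither oxygen next to the prenyl group is free. BCl3 (CH2Cl2, −78 → 0 °C), chelated to the two acetyl carbonyls, should then cleave the ethyl ether and both MOM ethers to 1-{3-[(3-acetyl-2,4-dihydroxy-6-methoxy-5-methylphenyl)methyl]-4-[(tert-butyldimethylsilyl)oxy]-2-hydroxy-5-(3-methylbut-2-en-1-yl)-6-[(triisopropylsilyl)oxy]phenyl}ethan-1-one F8. Bu4NF/AcOH removes both silyl groups, and the fallback comes back to the route at target 29.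

Further compounds
F1 | step 9 | 1-{3-[(dimethylamino)methyl]-2,6-dihydroxy-4-methoxy-5-methylphenyl}ethan-1-one | CN(C)Cc1c(OC)c(C)c(O)c(C(C)=O)c1O
F2 | step 9 | 1-[2,4,6-trihydroxy-3-(3-methylbut-2-en-1-yl)phenyl]ethan-1-one | CC(=O)c1c(O)cc(O)c(CC=C(C)C)c1O
F3 | step 9 | 2-acetyl-3-hydroxy-5-methoxy-4-methyl-6-methylidenecyclohexa-2,4-dien-1-one | C=C1C(=O)C(C(C)=O)=C(O)C(C)=C1OC
F4 | step 11 | N-{[2-ethoxy-4-hydroxy-3-(ArCH2)-5-(3-methylbut-2-en-1-yl)-6-[(triisopropylsilyl)oxy]phenyl]methylidene}-N-methylmethanaminium chloride | C[N+](C)=Cc1c(OCC)c(Cc2c(OC)c(C)c(OCOC)c(C(C)=O)c2OCOC)c(O)c(CC=C(C)C)c1O[Si](C(C)C)(C(C)C)C(C)C.[Cl-]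
F5 | step 11 | 2-ethoxy-4-hydroxy-3-(ArCH2)-5-(3-methylbut-2-en-1-yl)-6-[(triisopropylsilyl)oxy]benzaldehyde | CCOc1c(C=O)c(O[Si](C(C)C)(C(C)C)C(C)C)c(CC=C(C)C)c(O)c1Cc1c(OC)c(C)c(OCOC)c(C(C)=O)c1OCOC
F6 | step 11 | 2-(ArCH2)-3-ethoxy-4-(1-hydroxyethyl)-6-(3-methylbut-2-en-1-yl)-5-[(triisopropylsilyl)oxy]phenol (racemic) | CCOc1c(C(C)O)c(O[Si](C(C)C)(C(C)C)C(C)C)c(CC=C(C)C)c(O)c1Cc1c(OC)c(C)c(OCOC)c(C(C)=O)c1OCOC
F7 | step 12 | 1-{3-(ArCH2)-4-[(tert-butyldimethylsilyl)oxy]-2-ethoxy-5-(3-methylbut-2-en-1-yl)-6-[(triisopropylsilyl)oxy]phenyl}ethan-1-one | CCOc1c(C(C)=O)c(O[Si](C(C)C)(C(C)C)C(C)C)c(CC=C(C)C)c(O[Si](C)(C)C(C)(C)C)c1Cc1c(OC)c(C)c(OCOC)c(C(C)=O)c1OCOC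
F8 | step 12 | 1-{3-[(3-acetyl-2,4-dihydroxy-6-methoxy-5-methylphenyl)methyl]-4-[(tert-butyldimethylsilyl)oxy]-2-hydroxy-5-(3-methylbut-2-en-1-yl)-6-[(triisopropylsilyl)oxy]phenyl}ethan-1-one | Oc1c(C(C)=O)c(O[Si](C(C)C)(C(C)C)C(C)C)c(CC=C(C)C)c(O[Si](C)(C)C(C)(C)C)c1Cc1c(OC)c(C)c(O)c(C(C)=O)c1O
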